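The disconnection is the interflavan bond between C4 of the central catechin C ring and C8 of the A ring of the terminal catechin. In the key step a benzyl-protected gallocatechin-(4α→8)-catechin diacetate carrying a 4-(2-ethoxyethoxy) leaving group is ionised. The C4 cation is stabilised by O1 and the 5- and 7-benzyloxy groups of its A ring, and the neighbouring 3β-acetate bridges it on the β face as a temporary dioxolenium ring. C8 of tetra-O-benzylcatechin (flanked by O1 and 7-OBn) therefore enters from the α face. One operation forms the C–C bond, fixes the 4α (3,4-trans) centre and completes the trimer skeleton.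

Key step: step 8

Remark: the target is read as gallocatechin-(4α→8)-catechin-(4α→8)-catechin, with all three units 2R,3S (2,3-trans) and both interflavan bonds 3,4-trans. (+)-Catechin and (+)-gallocatechin are taken as commercial. The C4 configuration of the 4-(2-ethoxyethoxy) ethers is drawn 4β (pseudoaxial entry of the alcohol); it is of no consequence because that centre is ionised in the following coupling.

Step 1
Reactants: 1 (+)-catechin
Product: 2 5,7,3',4'-tetra-O-benzyl-(+)-catechin (2R,3S; 3-OH free)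
Conditions: BnBr (4.4 equiv), K2CO3, DMF, 0 °C to rt, Ar
Reagents that add atoms: benzyl bromide BrCc1ccccc1
Why: Williamson etherification in which K2CO3 deprotonates only the four phenols, so benzyl bromide alkylates them and leaves the secondary 3-OH and both stereocentres untouched.

Step 2
Reactants: 3 (+)-gallocatechin
Product: 4 5,7,3',4',5'-penta-O-benzyl-(+)-gallocatechin (2R,3S; 3-OH free)
Conditions: BnBr (5.5 equiv), K2CO3, degassed DMF, −10 °C to rt, Ar
Reagents that add atoms: benzyl bromide BrCc1ccccc1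
Why: Williamson etherification as in step 1, run cold and under argon because the pyrogallol B ring is easily oxidised as its phenolate; the five phenols are benzylated and C2/C3 are not touched.

Step 3
Reactants: 4 penta-O-benzyl-(+)-gallocatechin
Product: 5 4β-(2-ethoxyethoxy)-penta-O-benzylgallocatechin (2,3-trans-3,4-cis; 3-OH free)
Conditions: DDQ (2 equiv), 2-ethoxyethanol (excess), CH2Cl2, rt
Reagents that add atoms: 2-ethoxyethanol CCOCCO
Why: DDQ benzylic oxidation in which hydride is abstracted from C4, the only benzylic position conjugated with O1, 5-OBn and 7-OBn, and the cation is captured by 2-ethoxyethanol through pseudoaxial entry, which should place the new ether 4β (cis to the 3-OH).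

Step 4
Reactants: 5 4β-(2-ethoxyethoxy)-penta-O-benzylgallocatechin
Product: 6 3-O-acetyl-4β-(2-ethoxyethoxy)-penta-O-benzylgallocatechin
Conditions: Ac2O, pyridine, DMAP (cat.), rt
Reagents that add atoms: acetic anhydride CC(=O)OC(C)=O
Why: DMAP-catalysed acylation of the secondary 3-OH installs the participating acetate without touching any stereocentre.

Step 5
Reactants: 6 3-O-acetyl-4β-(2-ethoxyethoxy)-penta-O-benzylgallocatechin; 2 tetra-O-benzylcatechin (3 equiv, surplus recovered)
Product: 8 3-O-acetyl-penta-O-benzylgallocatechin-(4α→8)-tetra-O-benzylcatechin (lower 3-OH free), via dioxolenium triflate 7 (not isolated)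
Conditions: TMSOTf (0.2 equiv), CH2Cl2, −78 °C; aq. NaHCO3 quench
Reagents that add atoms: none
Why: Lewis acid-catalysed Friedel–Crafts flavan-4-yl cation condensation with neighbouring-group participation, in which ionisation of the C4 ether gives a cation that the 3β-acetate bridges as the β-face dioxolenium 7, so that C8 of 2 (in excess to outcompete self-condensation of 6) attacks from the α face and sets the 4α (3,4-trans) centre.

Step 6
Reactants: 8 3-O-acetyl-penta-O-benzylgallocatechin-(4α→8)-tetra-O-benzylcatechin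
Product: 9 3-O-acetyl-penta-O-benzylgallocatechin-(4α→8)-3-O-acetyl-tetra-O-benzylcatechin (diacetate)
Conditions: Ac2O, pyridine, DMAP (cat.), rt
Reagents that add atoms: acetic anhydride CC(=O)OC(C)=O
Why: DMAP-catalysed acylation of the remaining secondary 3-OH of the lower unit provides the participating group for the next coupling and touches no stereocentre.

Step 7
Reactants: 9 dimer diacetate
Product: 10 3-O-acetyl-penta-O-benzylgallocatechin-(4α→8)-3-O-acetyl-4β-(2-ethoxyethoxy)-tetra-O-benzylcatechin (dimeric electrophile)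
Conditions: DDQ (2 equiv), 2-ethoxyethanol (excess), CH2Cl2, rt
Reagents that add atoms: 2-ethoxyethanol CCOCCO
Why: DDQ benzylic oxidation as in step 3, expected at the lower C4 because it is the only C4 methylene, whereas the C4–H of the upper unit is a hindered methine between two ortho-disubstituted arenes that cannot easily align with the A-ring π system; the ether is drawn 4β by pseudoaxial entry.

Step 8
Reactants: 10 dimeric electrophile; 2 tetra-O-benzylcatechin (3 equiv, surplus recovered)
Product: 12 3-O-acetyl-penta-O-benzylgallocatechin-(4α→8)-3-O-acetyl-tetra-O-benzylcatechin-(4α→8)-tetra-O-benzylcatechin (terminal 3-OH free), via dimeric dioxolenium triflate 11 (not isolated)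
Conditions: TMSOTf (0.2 equiv), CH2Cl2, −78 °C; aq. NaHCO3 quench
Reagents that add atoms: none
Why: TMSOTf silylates the C4 ether oxygen of 10 and 2-ethoxyethanol departs, giving a C4 benzylic cation of the central C ring that is delocalised onto O1, 5-OBn and 7-OBn of its A ring (a quinone-methide oxocarbenium). The carbonyl oxygen of the 3β-acetate adds to this cation in a 5-exo-trig closure to give the cis-fused 1,3-dioxolan-2-ylium 11 on the β face, a temporary ring that is not in the target. C8 of 2 then opens 11 at C4 with inversion from the α face and the arenium ion loses a proton, so the new C4 centre is 4α (3,4-trans, 2,4-cis), controlled by the existing C3 centre through its acetate, and all three C-ring substituents end up equatorial. The closest known reaction type is the Lewis acid-catalysed flavan-4-yl cation Friedel–Crafts condensation with 3-O-acyl participation used for 4→8 proanthocyanidins, the analogue of 1,2-trans glycosylation with a 2-O-acyl donor. Site selectivity for C8 over C6 of 2 is needed and is secured because C8 lies between O1 and 7-OBn, the more nucleophilic and less hindered position of a 5,7-di-O-benzylflavan, while C6 sits between two benzyloxy groups. Excess 2 and −78 °C should keep the cation from attacking the product and keep the first interflavan bond from ionising.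

Step 9
Reactants: 12 protected trimer diacetate
Product: 13 penta-O-benzylgallocatechin-(4α→8)-tetra-O-benzylcatechin-(4α→8)-tetra-O-benzylcatechin (trideca-O-benzyl ether; three free 3-OH)
Conditions: n-Bu4NOH (40% aq., excess), THF, rt
Reagents that add atoms: none
Why: Ester saponification with a lipophilic hydroxide (acyl–oxygen cleavage) removes both hindered secondary acetates with retention at C3, while the benzyl ethers and the base-stable interflavan bonds survive.

Step 10
Reactants: 13 trideca-O-benzyl trimer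
Product: 14 gallocatechin-(4α→8)-catechin-(4α→8)-catechin (target)
Conditions: H2 (1 atm), Pd(OH)2/C, THF/MeOH/H2O, rt; filter and lyophilise under Ar
Reagents that add atoms: none
Why: Catalytic hydrogenolysis of the thirteen benzyl aryl ethers over Pd(OH)2/C under neutral conditions releases all phenols without touching the C–C interflavan bonds or any stereocentre.

Compound list

1 | (+)-catechin, (2R,3S) | Oc1cc(O)c2c(c1)O[C@H](c1ccc(O)c(O)c1)[C@@H](O)C2 | starting material
2 | 5,7,3',4'-tetra-O-benzyl-(+)-catechin | O(Cc3ccccc3)c1cc(OCc3ccccc3)c2c(c1)O[C@H](c1ccc(OCc3ccccc3)c(OCc3ccccc3)c1)[C@@H](O)C2 | intermediate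
3 | (+)-gallocatechin, (2R,3S) | Oc1cc(O)c2c(c1)O[C@H](c1cc(O)c(O)c(O)c1)[C@@H](O)C2 | starting material
4 | 5,7,3',4',5'-penta-O-benzyl-(+)-gallocatechin | O(Cc3ccccc3)c1cc(OCc3ccccc3)c2c(c1)O[C@H](c1cc(OCc3ccccc3)c(OCc3ccccc3)c(OCc3ccccc3)c1)[C@@H](O)C2 | intermediate
5 | 4β-(2-ethoxyethoxy)-penta-O-benzylgallocatechin (3-OH free) | O(Cc3ccccc3)c1cc(OCc3ccccc3)c2c(c1)O[C@H](c1cc(OCc3ccccc3)c(OCc3ccccc3)c(OCc3ccccc3)c1)[C@@H](O)[C@H]2OCCOCC | intermediate
6 | 3-O-acetyl-4β-(2-ethoxyethoxy)-penta-O-benzylgallocatechin | O(Cc3ccccc3)c1cc(OCc3ccccc3)c2c(c1)O[C@H](c1cc(OCc3ccccc3)c(OCc3ccccc3)c(OCc3ccccc3)c1)[C@@H](OC(C)=O)[C@H]2OCCOCC | intermediate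
7 | 3β,4β-cis-fused 2-methyl-1,3-dioxolan-2-ylium triflate of penta-O-benzylgallocatechin | O(Cc3ccccc3)c1cc(OCc3ccccc3)c2c(c1)O[C@H](c1cc(OCc3ccccc3)c(OCc3ccccc3)c(OCc3ccccc3)c1)[C@@H](OC(C)=[O+]4)[C@H]24.[O-]S(=O)(=O)C(F)(F)F | intermediate (not isolated)
8 | 3-O-acetyl-penta-O-benzylgallocatechin-(4α→8)-tetra-O-benzylcatechin | O(Cc3ccccc3)c1cc(OCc3ccccc3)c2c(c1)O[C@H](c1cc(OCc3ccccc3)c(OCc3ccccc3)c(OCc3ccccc3)c1)[C@@H](OC(C)=O)[C@@H]2c1c(OCc3ccccc3)cc(OCc3ccccc3)c2c1O[C@H](c1ccc(OCc3ccccc3)c(OCc3ccccc3)c1)[C@@H](O)C2 | intermediate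
9 | 3-O-acetyl-penta-O-benzylgallocatechin-(4α→8)-3-O-acetyl-tetra-O-benzylcatechin | O(Cc3ccccc3)c1cc(OCc3ccccc3)c2c(c1)O[C@H](c1cc(OCc3ccccc3)c(OCc3ccccc3)c(OCc3ccccc3)c1)[C@@H](OC(C)=O)[C@@H]2c1c(OCc3ccccc3)cc(OCc3ccccc3)c2c1O[C@H](c1ccc(OCc3ccccc3)c(OCc3ccccc3)c1)[C@@H](OC(C)=O)C2 | intermediate
10 | 3-O-acetyl-penta-O-benzylgallocatechin-(4α→8)-3-O-acetyl-4β-(2-ethoxyethoxy)-tetra-O-benzylcatechin | O(Cc3ccccc3)c1cc(OCc3ccccc3)c2c(c1)O[C@H](c1cc(OCc3ccccc3)c(OCc3ccccc3)c(OCc3ccccc3)c1)[C@@H](OC(C)=O)[C@@H]2c1c(OCc3ccccc3)cc(OCc3ccccc3)c2c1O[C@H](c1ccc(OCc3ccccc3)c(OCc3ccccc3)c1)[C@@H](OC(C)=O)[C@H]2OCCOCC | intermediate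
11 | 3β,4β-cis-fused 2-methyl-1,3-dioxolan-2-ylium triflate on the catechin unit of the dimer | O(Cc3ccccc3)c1cc(OCc3ccccc3)c2c(c1)O[C@H](c1cc(OCc3ccccc3)c(OCc3ccccc3)c(OCc3ccccc3)c1)[C@@H](OC(C)=O)[C@@H]2c1c(OCc3ccccc3)cc(OCc3ccccc3)c2c1O[C@H](c1ccc(OCc3ccccc3)c(OCc3ccccc3)c1)[C@@H](OC(C)=[O+]4)[C@H]24.[O-]S(=O)(=O)C(F)(F)F | intermediate (not isolated)
12 | 3-O-acetyl-penta-O-benzylgallocatechin-(4α→8)-3-O-acetyl-tetra-O-benzylcatechin-(4α→8)-tetra-O-benzylcatechin | O(Cc3ccccc3)c1cc(OCc3ccccc3)c2c(c1)O[C@H](c1cc(OCc3ccccc3)c(OCc3ccccc3)c(OCc3ccccc3)c1)[C@@H](OC(C)=O)[C@@H]2c1c(OCc3ccccc3)cc(OCc3ccccc3)c2c1O[C@H](c1ccc(OCc3ccccc3)c(OCc3ccccc3)c1)[C@@H](OC(C)=O)[C@@H]2c1c(OCc3ccccc3)cc(OCc3ccccc3)c2c1O[C@H](c1ccc(OCc3ccccc3)c(OCc3ccccc3)c1)[C@@H](O)C2 | intermediate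
13 | penta-O-benzylgallocatechin-(4α→8)-tetra-O-benzylcatechin-(4α→8)-tetra-O-benzylcatechin | O(Cc3ccccc3)c1cc(OCc3ccccc3)c2c(c1)O[C@H](c1cc(OCc3ccccc3)c(OCc3ccccc3)c(OCc3ccccc3)c1)[C@@H](O)[C@@H]2c1c(OCc3ccccc3)cc(OCc3ccccc3)c2c1O[C@H](c1ccc(OCc3ccccc3)c(OCc3ccccc3)c1)[C@@H](O)[C@@H]2c1c(OCc3ccccc3)cc(OCc3ccccc3)c2c1O[C@H](c1ccc(OCc3ccccc3)c(OCc3ccccc3)c1)[C@@H](O)C2 | intermediate
14 | gallocatechin-(4α→8)-catechin-(4α→8)-catechin | Oc1cc(O)c2c(c1)O[C@H](c1cc(O)c(O)c(O)c1)[C@@H](O)[C@@H]2c1c(O)cc(O)c2c1O[C@H](c1ccc(O)c(O)c1)[C@@H](O)[C@@H]2c1c(O)cc(O)c2c1O[C@H](c1ccc(O)c(O)c1)[C@@H](O)C2 | target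

Total step count: 10. Longest linear sequence: 9 steps (3 to 14, steps 2 to 10).

Steps most likely to fail

Step 8 (key coupling). What may go wrong is loss of site control at the nucleophile (attack through C6 in place of C8), further arylation of the product by a second cation, or acid-induced scission of the first interflavan bond. The fallback replaces C–H Friedel–Crafts attack by ipso-substitution of a C8 boronic acid, which fixes the site of attack by the position of boron and allows a near-equimolar ratio. It sets out from 2. Bromination with NBS in CH2Cl2 at −78 °C should give 8-bromo-5,7,3',4'-tetra-O-benzylcatechin F1. Bromine–lithium exchange with excess n-BuLi in THF at −78 °C (the alkoxide forms first), trapping with B(OMe)3 and aqueous work-up should give 5,7,3',4'-tetra-O-benzylcatechin-8-boronic acid F2. Coupling of F2 with 10 under TMSOTf in CH2Cl2 at −78 °C should proceed through the same dioxolenium 11 by attack of the boron-bearing carbon and loss of boron, and comes back to the route at 12.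

Step 7 (DDQ oxidation of the dimer). What may go wrong is hydride abstraction at the wrong site (the doubly benzylic C4–H of the upper unit or a C2–H) or over-oxidation of the electron-rich dimer.

Step 2 (pentabenzylation of gallocatechin). What may go wrong is air oxidation of the pyrogallol phenolates and competing C-benzylation while several free phenolates are present under base. The fallback avoids a pool of free phenolates by protecting-group interchange through the air-stable peracetate. It sets out from 3. Peracetylation (Ac2O, pyridine) should give hexa-O-acetylgallocatechin F3. Treatment with BnBr, K2CO3 and KI in refluxing acetone should cleave each phenolic acetate and benzylate the phenolate as it forms, giving 3-O-acetyl-5,7,3',4',5'-penta-O-benzylgallocatechin F4. Methanolysis of the remaining aliphatic acetate (K2CO3, MeOH/THF) comes back to the route at 4.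

Further compounds

F1 | step 8 | 8-bromo-5,7,3',4'-tetra-O-benzylcatechin | Brc1c(OCc3ccccc3)cc(OCc3ccccc3)c2c1O[C@H](c1ccc(OCc3ccccc3)c(OCc3ccccc3)c1)[C@@H](O)C2
F2 | step 8 | 5,7,3',4'-tetra-O-benzylcatechin-8-boronic acid | OB(O)c1c(OCc3ccccc3)cc(OCc3ccccc3)c2c1O[C@H](c1ccc(OCc3ccccc3)c(OCc3ccccc3)c1)[C@@H](O)C2
F3 | step 2 | hexa-O-acetyl-(+)-gallocatechin | CC(=O)Oc1cc(OC(C)=O)c2c(c1)O[C@H](c1cc(OC(C)=O)c(OC(C)=O)c(OC(C)=O)c1)[C@@H](OC(C)=O)C2
F4 | step 2 | 3-O-acetyl-5,7,3',4',5'-penta-O-benzylgallocatechin | O(Cc3ccccc3)c1cc(OCc3ccccc3)c2c(c1)O[C@H](c1cc(OCc3ccccc3)c(OCc3ccccc3)c(OCc3ccccc3)c1)[C@@H](OC(C)=O)C2
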